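**Plan**

- Retrosynthesis: remove the benzyl-protected phenol ester and the ring A epoxide, trace the C7 carbinol and C5 oxygen to a ring B dienone, then cut ring B at C5–C6 and C8–C8a (azulene numbering).
- Enabling feature: in ring B the carbinol carbon C7 with its two methylene neighbours C6 and C8 is a three-carbon unit, and C5–C4–C3a–C8a (acyloxy carbon, isopropyl carbon, both fusion carbons) is a four-carbon diene unit already attached to ring A.
- Forward: ring A comes from 3-ethoxycyclopentenone; ring B is closed onto it in one operation by carbenoid cyclopropanation of a cyclopentenyl diene followed by Cope rearrangement.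
- Ring B is then dehydrogenated, methylated, transposed, hydroxylated, reduced and acylated; ring A is unmasked, turned into the methylcyclopentene and epoxidised.
- Stereochemistry: C8a from the chiral dirhodium catalyst; C7 from a chiral copper–boryl addition; C3a and C4 from dissolving-metal reduction and equilibration; C5 and the epoxide by delivery from the C7 hydroxyl.

Key step: step 6

Numbering: bicyclic compounds are numbered as azulenes (ring A = C1–C3, C3a, C8a; ring B = C3a, C4–C8, C8a); β is the face of H-3a in the target, α the face of H-8a.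

Assumption: the senses of induction of Rh2(R-PTAD)4 (step 6) and of (S,S)-QuinoxP* (step 11) are taken from simpler dienes and 3-methylcycloalkenones; if a first run shows the opposite sense, the antipodal catalyst or ligand is used with no other change.

**Route**

Step 1
Reactants: 1 2-bromo-3-methylbut-1-ene; 2 3-ethoxycyclopent-2-en-1-one
Product: 5 3-(3-methylbut-1-en-2-yl)cyclopent-2-en-1-one, via alkenyllithium 3 (not isolated), via lithium carbinolate 4 (not isolated)
Conditions: t-BuLi (2 equiv), Et2O, −78 °C; 2, −78 → 0 °C; 1 M HCl, 23 °C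
Reagents that add atoms: water, O
Why: Bromine–lithium exchange gives the alkenyllithium, which adds 1,2 to the vinylogous ester, and aqueous acid then hydrolyses the enol ether with loss of the tertiary hydroxyl (Stork–Danheiser alkylative enone transposition), so the dienone forms without any stereocentre.

Step 2
Reactants: 5 3-(3-methylbut-1-en-2-yl)cyclopent-2-en-1-one
Product: 6 7-(3-methylbut-1-en-2-yl)-1,4-dioxaspiro[4.4]non-6-ene
Conditions: Me3SiOCH2CH2OSiMe3, Me3SiOTf (5 mol%), CH2Cl2, −78 → −20 °C; pyridine quench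
Reagents that add atoms: 1,2-bis(trimethylsilyloxy)ethane, C[Si](C)(C)OCCO[Si](C)(C)C
Why: Aprotic silyl-triflate-catalysed ketalisation with the bis-silyl ether of ethylene glycol should give the dioxolane at low temperature without moving the ring alkene out of conjugation, leaving the 2-substituted 1,3-diene needed in step 6.

Step 3
Reactants: 7 2,2,6-trimethyl-4H-1,3-dioxin-4-one; 8 2-(trimethylsilyl)ethan-1-ol
Product: 10 2-(trimethylsilyl)ethyl 3-oxobutanoate, via acetylketene 9 (not isolated)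
Conditions: xylenes, 135 °C, acetone distilled off
Reagents that add atoms: none
Why: Thermal retro-(4+2) cleavage of the dioxinone releases acetylketene, which the alcohol traps as the acetoacetate (acetoacetylation with the diketene–acetone adduct).

Step 4
Reactants: 10 2-(trimethylsilyl)ethyl 3-oxobutanoate
Product: 11 2-(trimethylsilyl)ethyl 2-diazo-3-oxobutanoate
Conditions: 4-AcNHC6H4SO2N3, Et3N, MeCN, 0 → 23 °C
Reagents that add atoms: 4-acetamidobenzenesulfonyl azide, CC(=O)Nc1ccc(cc1)S(=O)(=O)N=[N+]=[N-]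
Why: Regitz diazo transfer to the doubly activated methylene of a β-keto ester is general and leaves the silylethyl ester untouched.

Step 5
Reactants: 11 2-(trimethylsilyl)ethyl 2-diazo-3-oxobutanoate
Product: 12 2-(trimethylsilyl)ethyl 3-[(tert-butyldimethylsilyl)oxy]-2-diazobut-3-enoate
Conditions: t-BuMe2SiOTf, Et3N, CH2Cl2, 0 °C
Reagents that add atoms: tert-butyldimethylsilyl trifluoromethanesulfonate, CC(C)(C)[Si](C)(C)OS(=O)(=O)C(F)(F)F
Why: Soft enolisation of the acetyl group and O-silylation give the 2-siloxyvinyl diazoacetate, the three-carbon partner; the fluoride-labile ester is chosen so that the carboxyl group can be removed later under neutral conditions.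

Step 6
Reactants: 6 7-(3-methylbut-1-en-2-yl)-1,4-dioxaspiro[4.4]non-6-ene; 12 2-(trimethylsilyl)ethyl 3-[(tert-butyldimethylsilyl)oxy]-2-diazobut-3-enoate
Product: 14 2-(trimethylsilyl)ethyl (8aS)-7-[(tert-butyldimethylsilyl)oxy]-1,1-(ethylenedioxy)-4-(propan-2-yl)-1,2,3,5,8,8a-hexahydroazulene-6-carboxylate, via cis-divinylcyclopropane 13 (not isolated)
Conditions: Rh2(R-PTAD)4 (dirhodium tetrakis[(R)-(1-adamantyl)(N-phthalimido)acetate], 1 mol%), hexanes, −26 °C, 12 added over 2 h to 6 (1.5 equiv); then 23 → 50 °C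
Reagents that add atoms: none
Why: The divalent rhodium carboxylate converts 12 into a donor/acceptor vinylcarbenoid that should cyclopropanate the terminal 1,1-disubstituted alkene of 6 (forming C5–C6) to give 13, with the cyclopentenyl group cis to the siloxyvinyl group as conjugating substituents normally are in such carbene transfers. 13 should then undergo a Cope rearrangement through the boat transition state, breaking the cyclopropane bond between its two quaternary carbons and forming C8–C8a; the closest known reaction type is the tandem cyclopropanation/Cope rearrangement (formal (4+3) cycloaddition) of vinyldiazoacetates with dienes. The three-membered ring closes by (2+1) carbene addition and is transient, and ring B closes in the (3,3)-sigmatropic step as a seven-membered 1,4-diene. The single new stereocentre C8a is fixed by the absolute configuration of the cyclopropane, which the chiral carboxylate ligands set during carbene transfer and the suprafacial boat rearrangement relays to carbon. The step needs site selectivity, cis selectivity and face selectivity: the first follows from the lower substitution of the exocyclic alkene (the ring alkene is trisubstituted), the second from the conjugating cyclopentenyl group and the third from the catalyst, while the ketal keeps C8a from lying alpha to a carbonyl group.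

Step 7
Reactants: 14 2-(trimethylsilyl)ethyl (8aS)-7-[(tert-butyldimethylsilyl)oxy]-1,1-(ethylenedioxy)-4-(propan-2-yl)-1,2,3,5,8,8a-hexahydroazulene-6-carboxylate
Product: 16 2-(trimethylsilyl)ethyl (8aS)-1,1-(ethylenedioxy)-7-oxo-6-(phenylselanyl)-4-(propan-2-yl)-1,2,3,5,6,7,8,8a-octahydroazulene-6-carboxylate (C6 epimers), via keto ester 15 (not isolated)
Conditions: HF·pyridine, pyridine, THF, 0 °C; then PhSeCl, pyridine, CH2Cl2, 0 °C
Reagents that add atoms: benzeneselenenyl chloride, Cl[Se]c1ccccc1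
Why: Buffered fluoride should cleave the silyl enol ether but not the silylethyl ester at 0 °C, and the enol of the β-keto ester is then selenenylated at C6 by the PhSeCl–pyridine complex (α-selenenylation of a β-dicarbonyl compound), which marks C6 for the later unsaturation and removes its acidic hydrogen; the C6 configuration is irrelevant.

Step 8
Reactants: 16 2-(trimethylsilyl)ethyl (8aS)-1,1-(ethylenedioxy)-7-oxo-6-(phenylselanyl)-4-(propan-2-yl)-1,2,3,5,6,7,8,8a-octahydroazulene-6-carboxylate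
Product: 19 (8aS)-1,1-(ethylenedioxy)-4-(propan-2-yl)-2,3,8,8a-tetrahydroazulen-7(1H)-one, via seleno ketone 17 (not isolated), via selenoxide 18 (not isolated)
Conditions: Bu4NF, THF, 23 °C; aq. work-up; then NaIO4, NaHCO3, THF/MeOH/H2O, 0 → 23 °C
Reagents that add atoms: none
Why: Fluoride fragments the silylethyl ester to ethene, Me3SiF and a β-keto carboxylate that loses CO2, and periodate oxidation with selenoxide syn-elimination can only take a hydrogen from C5, so the enone should form regiospecifically in conjugation with C3a=C4.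

Step 9
Reactants: 19 (8aS)-1,1-(ethylenedioxy)-4-(propan-2-yl)-2,3,8,8a-tetrahydroazulen-7(1H)-one
Product: 20 (8aS)-1,1-(ethylenedioxy)-7-methyl-4-(propan-2-yl)-1,2,3,7,8,8a-hexahydroazulen-7-ol (C7 epimers)
Conditions: MeLi, Et2O, −78 °C; aq. NH4Cl
Reagents that add atoms: methyllithium, [Li]C
Why: The hard organolithium should add 1,2 to the dienone carbonyl faster than it enolises it at −78 °C, and the C7 configuration does not matter because C7 becomes trigonal in step 10.

Step 10
Reactants: 20 (8aS)-1,1-(ethylenedioxy)-7-methyl-4-(propan-2-yl)-1,2,3,7,8,8a-hexahydroazulen-7-ol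
Product: 21 (8aS)-1,1-(ethylenedioxy)-7-methyl-4-(propan-2-yl)-2,3,8,8a-tetrahydroazulen-5(1H)-one
Conditions: C5H5NH[CrO3Cl] (pyridinium chlorochromate, 2 equiv), 4 Å MS, CH2Cl2, 23 °C
Reagents that add atoms: pyridinium chlorochromate, [O-][Cr](=O)(=O)Cl.c1cc[nH+]cc1
Why: In the Babler–Dauben oxidative transposition the hexavalent chromium ester of the tertiary allylic alcohol shifts (3,3) to C5 and is oxidised there, putting the carbonyl on the future acyloxy carbon next to C3a=C4; the vinylogous shift to C3a is unproductive because that carbon has no hydrogen.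

Step 11
Reactants: 21 (8aS)-1,1-(ethylenedioxy)-7-methyl-4-(propan-2-yl)-2,3,8,8a-tetrahydroazulen-5(1H)-one
Product: 23 (8aS)-1,1-(ethylenedioxy)-7β-hydroxy-7α-methyl-4-(propan-2-yl)-2,3,6,7,8,8a-hexahydroazulen-5(1H)-one, via tertiary boronate 22 (not isolated)
Conditions: [Cu(MeCN)4]PF6 (5 mol%), (S,S)-QuinoxP* (6 mol%), LiOt-Bu (10 mol%), B2pin2, DMSO, 23 °C; then NaBO3·4H2O, THF/H2O, 23 °C
Reagents that add atoms: sodium perborate, [Na+].[O-]OB=O
Why: Enantioselective conjugate borylation of a β-methyl cyclic enone by a chiral bisphosphine complex of monovalent copper should occur at the less hindered C6=C7 enone only, with the ligand placing boron on the β face of C7 (anti to H-8a), and perborate then oxidises the C–B bond with retention to the tertiary alcohol.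

Step 12
Reactants: 23 (8aS)-1,1-(ethylenedioxy)-7β-hydroxy-7α-methyl-4-(propan-2-yl)-2,3,6,7,8,8a-hexahydroazulen-5(1H)-one
Product: 25 (3aβH,8aαH)-1,1-(ethylenedioxy)-7β-hydroxy-7α-methyl-4β-(propan-2-yl)-2,3,3a,4,6,7,8,8a-octahydroazulen-5(1H)-one, via dilithium enolate 24 (not isolated)
Conditions: Li (6 equiv), NH3/THF, −78 °C, inverse addition of 23 with t-BuOH (1 equiv); solid NH4Cl; then DBU (0.2 equiv), PhMe, 23 °C
Reagents that add atoms: none
Why: Dissolving-metal (Birch-type) reduction of the tetrasubstituted enone should protonate the β-carbanion axially to give the trans ring fusion (H-3a β, anti to H-8a), and the C4 centre alpha to the ketone is equilibrated to the equatorial β-isopropyl epimer, trans to C3; adding the substrate to excess metal should let electron transfer outrun retro-aldol cleavage of the C7 lithium alkoxide.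

Step 13
Reactants: 25 (3aβH,8aαH)-1,1-(ethylenedioxy)-7β-hydroxy-7α-methyl-4β-(propan-2-yl)-2,3,3a,4,6,7,8,8a-octahydroazulen-5(1H)-one
Product: 26 (3aβH,8aαH)-1,1-(ethylenedioxy)-7α-methyl-4β-(propan-2-yl)decahydroazulene-5α,7β-diol
Conditions: Me4NBH(OAc)3, AcOH/MeCN (1:1), −30 → −20 °C
Reagents that add atoms: none
Why: In the Evans–Saksena reduction the 7β-hydroxyl exchanges onto boron and delivers hydride to the β face of the C5 carbonyl through a chair transition state, which should give the 1,3-anti diol with the 5α-hydroxyl equatorial and trans to the isopropyl group.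

Step 14
Reactants: 26 (3aβH,8aαH)-1,1-(ethylenedioxy)-7α-methyl-4β-(propan-2-yl)decahydroazulene-5α,7β-diol; 27 4-(benzyloxy)benzoyl chloride
Product: 28 (3aβH,8aαH)-1,1-(ethylenedioxy)-7β-hydroxy-7α-methyl-4β-(propan-2-yl)decahydroazulen-5α-yl 4-(benzyloxy)benzoate
Conditions: Et3N, DMAP (0.2 equiv), CH2Cl2, 0 → 23 °C
Reagents that add atoms: none
Why: DMAP-catalysed acyl transfer should esterify the secondary C5 hydroxyl and leave the tertiary C7 hydroxyl alone, and the benzyl ether keeps the phenol inert through the base, hydride and Mitsunobu steps.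

Step 15
Reactants: 28 (3aβH,8aαH)-1,1-(ethylenedioxy)-7β-hydroxy-7α-methyl-4β-(propan-2-yl)decahydroazulen-5α-yl 4-(benzyloxy)benzoate
Product: 29 (3aβH,8aαH)-7β-hydroxy-7α-methyl-1-oxo-4β-(propan-2-yl)decahydroazulen-5α-yl 4-(benzyloxy)benzoate
Conditions: 1 M HCl, THF, 0 → 23 °C
Reagents that add atoms: water, O
Why: Acid hydrolysis of the dioxolane frees the C1 ketone under conditions that the ester, benzyl ether and non-allylic tertiary alcohol tolerate; the reaction is stopped at full conversion to limit acid-catalysed epimerisation of C8a, now alpha to a ketone.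

Step 16
Reactants: 29 (3aβH,8aαH)-7β-hydroxy-7α-methyl-1-oxo-4β-(propan-2-yl)decahydroazulen-5α-yl 4-(benzyloxy)benzoate
Product: 33 (3aβH,8aαH)-7β-hydroxy-7α-methyl-2-methylidene-1-oxo-4β-(propan-2-yl)decahydroazulen-5α-yl 4-(benzyloxy)benzoate, via dilithium enolate 30 (not isolated), via Mannich base 31 (not isolated), via ammonium iodide 32 (not isolated)
Conditions: LiN(i-Pr)2 (2.2 equiv), THF, −78 °C; Me2N=CH2 I, −78 → 0 °C; aq. work-up; MeI, CH2Cl2, 23 °C; aq. NaHCO3, 23 °C
Reagents that add atoms: N,N-dimethylmethyleneiminium iodide, C=[N+](C)C.[I-]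
Why: Kinetic deprotonation takes the C2 methylene and not the C8a methine, the enolate undergoes a Mannich reaction with the iminium salt, and quaternisation followed by E1cB loss of trimethylamine gives the exocyclic enone (Eschenmoser methylenation); the lithium alkoxide at C7 is anti to the C5 ester and cannot reach it.

Step 17
Reactants: 33 (3aβH,8aαH)-7β-hydroxy-7α-methyl-2-methylidene-1-oxo-4β-(propan-2-yl)decahydroazulen-5α-yl 4-(benzyloxy)benzoate
Product: 34 (3aβH,8aαH)-1,7β-dihydroxy-7α-methyl-2-methylidene-4β-(propan-2-yl)decahydroazulen-5α-yl 4-(benzyloxy)benzoate (C1 epimers)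
Conditions: NaBH4, CeCl3·7H2O, MeOH, −40 °C
Reagents that add atoms: none
Why: Luche reduction gives clean 1,2-reduction of the reactive exocyclic enone (used without storage) and spares the aryl ester; the C1 carbinol configuration is erased in step 18.

Step 18
Reactants: 34 (3aβH,8aαH)-1,7β-dihydroxy-7α-methyl-2-methylidene-4β-(propan-2-yl)decahydroazulen-5α-yl 4-(benzyloxy)benzoate
Product: 37 (3aβH,8aαH)-7β-hydroxy-2,7α-dimethyl-4β-(propan-2-yl)-3,3a,4,5,6,7,8,8a-octahydroazulen-5α-yl 4-(benzyloxy)benzoate, via sulfonylhydrazine 35 (not isolated), via allylic diazene 36 (not isolated)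
Conditions: 2-O2NC6H4SO2NHNH2, PPh3, EtO2CN=NCO2Et, THF, −30 °C; then 23 °C
Reagents that add atoms: none
Why: Mitsunobu displacement of the secondary allylic alcohol by the sulfonyl hydrazide, loss of sulfinic acid and retro-ene loss of N2 from the diazene (Myers reductive 1,3-transposition) should deliver hydrogen to the exocyclic methylene and move the alkene to C1=C2, creating no stereocentre and leaving the tertiary alcohol untouched.

Step 19
Reactants: 37 (3aβH,8aαH)-7β-hydroxy-2,7α-dimethyl-4β-(propan-2-yl)-3,3a,4,5,6,7,8,8a-octahydroazulen-5α-yl 4-(benzyloxy)benzoate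
Product: 38 (3aβH,8aαH)-1β,2β-epoxy-7β-hydroxy-2α,7α-dimethyl-4β-(propan-2-yl)decahydroazulen-5α-yl 4-(benzyloxy)benzoate
Conditions: VO(acac)2 (5 mol%), t-BuOOH (decane), CH2Cl2, 0 → 23 °C
Reagents that add atoms: tert-butyl hydroperoxide, CC(C)(C)OO
Why: In this vanadium-catalysed hydroxyl-directed epoxidation the 7β-hydroxyl, bishomoallylic to C1 and axial or isoclinal on the trans-fused twist-chair, should bind the metal peroxide and deliver oxygen to the β face of the trisubstituted alkene; the syn epoxy alcohol cannot cyclise because backside attack at C1 is out of reach.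

Step 20
Reactants: 38 (3aβH,8aαH)-1β,2β-epoxy-7β-hydroxy-2α,7α-dimethyl-4β-(propan-2-yl)decahydroazulen-5α-yl 4-(benzyloxy)benzoate
Product: 39 (1S,2R,3aR,4S,5S,7R,8aS)-1,2-epoxy-7-hydroxy-2,7-dimethyl-4-(propan-2-yl)decahydroazulen-5-yl 4-hydroxybenzoate
Conditions: H2 (1 atm), Pd/C (10%), EtOAc, 23 °C
Reagents that add atoms: none
Why: Hydrogenolysis of the benzyl aryl ether over palladium on carbon is fast under neutral conditions, under which the non-benzylic trisubstituted epoxide, the ester and the tertiary alcohol should survive.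

**Compound list**

1 | 2-bromo-3-methylbut-1-ene | CC(C)C(Br)=C | starting material
2 | 3-ethoxycyclopent-2-en-1-one | CCOC1=CC(=O)CC1 | starting material
3 | (3-methylbut-1-en-2-yl)lithium | [Li]C(=C)C(C)C | intermediate
4 | lithium 3-ethoxy-1-(3-methylbut-1-en-2-yl)cyclopent-2-en-1-olate | CCOC1=CC(O[Li])(CC1)C(=C)C(C)C | intermediate
5 | 3-(3-methylbut-1-en-2-yl)cyclopent-2-en-1-one | CC(C)C(=C)C1=CC(=O)CC1 | intermediate
6 | 7-(3-methylbut-1-en-2-yl)-1,4-dioxaspiro[4.4]non-6-ene | CC(C)C(=C)C1=CC2(CC1)OCCO2 | intermediate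
7 | 2,2,6-trimethyl-4H-1,3-dioxin-4-one | CC1=CC(=O)OC(C)(C)O1 | starting material
8 | 2-(trimethylsilyl)ethan-1-ol | C[Si](C)(C)CCO | starting material
9 | acetylketene | CC(=O)C=C=O | intermediate
10 | 2-(trimethylsilyl)ethyl 3-oxobutanoate | CC(=O)CC(=O)OCC[Si](C)(C)C | intermediate
11 | 2-(trimethylsilyl)ethyl 2-diazo-3-oxobutanoate | CC(=O)C(=[N+]=[N-])C(=O)OCC[Si](C)(C)C | intermediate
12 | 2-(trimethylsilyl)ethyl 3-[(tert-butyldimethylsilyl)oxy]-2-diazobut-3-enoate | C=C(O[Si](C)(C)C(C)(C)C)C(=[N+]=[N-])C(=O)OCC[Si](C)(C)C | intermediate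
13 | 2-(trimethylsilyl)ethyl 1-{1-[(tert-butyldimethylsilyl)oxy]ethenyl}-2-(1,4-dioxaspiro[4.4]non-6-en-7-yl)-2-(propan-2-yl)cyclopropane-1-carboxylate (siloxyvinyl and cyclopentenyl groups cis) | C[Si](C)(C)CCOC(=O)[C@@]1(C(O[Si](C)(C)C(C)(C)C)=C)C[C@]1(C(C)C)C1=CC2(CC1)OCCO2 | intermediate
14 | 2-(trimethylsilyl)ethyl (8aS)-7-[(tert-butyldimethylsilyl)oxy]-1,1-(ethylenedioxy)-4-(propan-2-yl)-1,2,3,5,8,8a-hexahydroazulene-6-carboxylate | CC(C)C1=C2CCC3(OCCO3)[C@H]2CC(O[Si](C)(C)C(C)(C)C)=C(C(=O)OCC[Si](C)(C)C)C1 | intermediate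
15 | 2-(trimethylsilyl)ethyl (8aS)-1,1-(ethylenedioxy)-7-oxo-4-(propan-2-yl)-1,2,3,5,6,7,8,8a-octahydroazulene-6-carboxylate | CC(C)C1=C2CCC3(OCCO3)[C@H]2CC(=O)C(C(=O)OCC[Si](C)(C)C)C1 | intermediate
16 | 2-(trimethylsilyl)ethyl (8aS)-1,1-(ethylenedioxy)-7-oxo-6-(phenylselanyl)-4-(propan-2-yl)-1,2,3,5,6,7,8,8a-octahydroazulene-6-carboxylate (C6 epimers) | CC(C)C1=C2CCC3(OCCO3)[C@H]2CC(=O)C([Se]c4ccccc4)(C(=O)OCC[Si](C)(C)C)C1 | intermediate
17 | (8aS)-1,1-(ethylenedioxy)-6-(phenylselanyl)-4-(propan-2-yl)-2,3,5,6,8,8a-hexahydroazulen-7(1H)-one | CC(C)C1=C2CCC3(OCCO3)[C@H]2CC(=O)C([Se]c4ccccc4)C1 | intermediate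
18 | (8aS)-1,1-(ethylenedioxy)-6-(phenylseleninyl)-4-(propan-2-yl)-2,3,5,6,8,8a-hexahydroazulen-7(1H)-one | CC(C)C1=C2CCC3(OCCO3)[C@H]2CC(=O)C([Se](=O)c4ccccc4)C1 | intermediate
19 | (8aS)-1,1-(ethylenedioxy)-4-(propan-2-yl)-2,3,8,8a-tetrahydroazulen-7(1H)-one | CC(C)C1=C2CCC3(OCCO3)[C@H]2CC(=O)C=C1 | intermediate
20 | (8aS)-1,1-(ethylenedioxy)-7-methyl-4-(propan-2-yl)-1,2,3,7,8,8a-hexahydroazulen-7-ol (C7 epimers) | CC(C)C1=C2CCC3(OCCO3)[C@H]2CC(C)(O)C=C1 | intermediate
21 | (8aS)-1,1-(ethylenedioxy)-7-methyl-4-(propan-2-yl)-2,3,8,8a-tetrahydroazulen-5(1H)-one | CC(C)C1=C2CCC3(OCCO3)[C@H]2CC(C)=CC1=O | intermediate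
22 | (8aS)-1,1-(ethylenedioxy)-7α-methyl-4-(propan-2-yl)-7β-(4,4,5,5-tetramethyl-1,3,2-dioxaborolan-2-yl)-2,3,6,7,8,8a-hexahydroazulen-5(1H)-one | CC(C)C1=C2CCC3(OCCO3)[C@H]2C[C@@](C)(B4OC(C)(C)C(C)(C)O4)CC1=O | intermediate
23 | (8aS)-1,1-(ethylenedioxy)-7β-hydroxy-7α-methyl-4-(propan-2-yl)-2,3,6,7,8,8a-hexahydroazulen-5(1H)-one | CC(C)C1=C2CCC3(OCCO3)[C@H]2C[C@@](C)(O)CC1=O | intermediate
24 | dilithium enolate–alkoxide of 25 (C4=C5 enolate, 3aβ-H, 8aα-H) | CC(C)C=1[C@@H]2CCC3(OCCO3)[C@H]2C[C@@](C)(O[Li])CC=1O[Li] | intermediate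
25 | (3aβH,8aαH)-1,1-(ethylenedioxy)-7β-hydroxy-7α-methyl-4β-(propan-2-yl)-2,3,3a,4,6,7,8,8a-octahydroazulen-5(1H)-one | CC(C)[C@H]1[C@@H]2CCC3(OCCO3)[C@H]2C[C@@](C)(O)CC1=O | intermediate
26 | (3aβH,8aαH)-1,1-(ethylenedioxy)-7α-methyl-4β-(propan-2-yl)decahydroazulene-5α,7β-diol | CC(C)[C@H]1[C@@H]2CCC3(OCCO3)[C@H]2C[C@@](C)(O)C[C@@H]1O | intermediate
27 | 4-(benzyloxy)benzoyl chloride | O=C(Cl)c1ccc(OCc2ccccc2)cc1 | starting material
28 | (3aβH,8aαH)-1,1-(ethylenedioxy)-7β-hydroxy-7α-methyl-4β-(propan-2-yl)decahydroazulen-5α-yl 4-(benzyloxy)benzoate | CC(C)[C@H]1[C@@H]2CCC3(OCCO3)[C@H]2C[C@@](C)(O)C[C@@H]1OC(=O)c1ccc(OCc2ccccc2)cc1 | intermediate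
29 | (3aβH,8aαH)-7β-hydroxy-7α-methyl-1-oxo-4β-(propan-2-yl)decahydroazulen-5α-yl 4-(benzyloxy)benzoate | CC(C)[C@H]1[C@@H]2CCC(=O)[C@H]2C[C@@](C)(O)C[C@@H]1OC(=O)c1ccc(OCc2ccccc2)cc1 | intermediate
30 | dilithium C1=C2 enolate–C7 alkoxide of 29 | CC(C)[C@H]1[C@@H]2CC=C(O[Li])[C@H]2C[C@@](C)(O[Li])C[C@@H]1OC(=O)c1ccc(OCc2ccccc2)cc1 | intermediate
31 | 2-[(dimethylamino)methyl] derivative of 29 (C2 epimers) | CC(C)[C@H]1[C@@H]2CC(CN(C)C)C(=O)[C@H]2C[C@@](C)(O)C[C@@H]1OC(=O)c1ccc(OCc2ccccc2)cc1 | intermediate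
32 | 2-[(trimethylammonio)methyl] derivative of 29, iodide (C2 epimers) | CC(C)[C@H]1[C@@H]2CC(C[N+](C)(C)C)C(=O)[C@H]2C[C@@](C)(O)C[C@@H]1OC(=O)c1ccc(OCc2ccccc2)cc1.[I-] | intermediate
33 | (3aβH,8aαH)-7β-hydroxy-7α-methyl-2-methylidene-1-oxo-4β-(propan-2-yl)decahydroazulen-5α-yl 4-(benzyloxy)benzoate | CC(C)[C@H]1[C@@H]2CC(=C)C(=O)[C@H]2C[C@@](C)(O)C[C@@H]1OC(=O)c1ccc(OCc2ccccc2)cc1 | intermediate
34 | (3aβH,8aαH)-1,7β-dihydroxy-7α-methyl-2-methylidene-4β-(propan-2-yl)decahydroazulen-5α-yl 4-(benzyloxy)benzoate (C1 epimers) | CC(C)[C@H]1[C@@H]2CC(=C)C(O)[C@H]2C[C@@](C)(O)C[C@@H]1OC(=O)c1ccc(OCc2ccccc2)cc1 | intermediate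
35 | 1-[1-(2-nitrobenzenesulfonyl)hydrazin-1-yl] analogue of 34 (N in place of the C1 hydroxyl) | CC(C)[C@H]1[C@@H]2CC(=C)C(N(N)S(=O)(=O)c3ccccc3[N+](=O)[O-])[C@H]2C[C@@](C)(O)C[C@@H]1OC(=O)c1ccc(OCc2ccccc2)cc1 | intermediate
36 | 1-diazenyl analogue of 34 (allylic monoalkyl diazene) | CC(C)[C@H]1[C@@H]2CC(=C)C(N=N)[C@H]2C[C@@](C)(O)C[C@@H]1OC(=O)c1ccc(OCc2ccccc2)cc1 | intermediate
37 | (3aβH,8aαH)-7β-hydroxy-2,7α-dimethyl-4β-(propan-2-yl)-3,3a,4,5,6,7,8,8a-octahydroazulen-5α-yl 4-(benzyloxy)benzoate | CC(C)[C@H]1[C@@H]2CC(C)=C[C@H]2C[C@@](C)(O)C[C@@H]1OC(=O)c1ccc(OCc2ccccc2)cc1 | intermediate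
38 | (3aβH,8aαH)-1β,2β-epoxy-7β-hydroxy-2α,7α-dimethyl-4β-(propan-2-yl)decahydroazulen-5α-yl 4-(benzyloxy)benzoate | CC(C)[C@H]1[C@@H]2C[C@@]3(C)O[C@H]3[C@H]2C[C@@](C)(O)C[C@@H]1OC(=O)c1ccc(OCc2ccccc2)cc1 | intermediate
39 | (1S,2R,3aR,4S,5S,7R,8aS)-1,2-epoxy-7-hydroxy-2,7-dimethyl-4-(propan-2-yl)decahydroazulen-5-yl 4-hydroxybenzoate | CC(C)[C@H]1[C@@H]2C[C@@]3(C)O[C@H]3[C@H]2C[C@@](C)(O)C[C@@H]1OC(=O)c1ccc(O)cc1 | target

**Step count**

Total: 20 steps. Longest linear sequence: 18 steps (steps 3–5 and 6–20, from 7 and 8 to 39). Steps 1 and 2 are a two-step branch that joins at step 6.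

**Three steps most likely to fail**

Step 11. Face selection at the new tertiary centre may be poor on the cross-conjugated dienone, and the catalytic alkoxide may remove the γ-hydrogen at C8a and erode the ring-fusion centre. The fallback sets out from 21 and makes the C7–O bond by Weitz–Scheffer epoxidation of the less hindered enone (t-BuOOH, catalytic benzyltrimethylammonium hydroxide, THF, 0 °C, short contact time). This should give (8aS)-6β,7β-epoxy-1,1-(ethylenedioxy)-7α-methyl-4-(propan-2-yl)-2,3,6,7,8,8a-hexahydroazulen-5(1H)-one F1. Reductive cleavage of its Cα–O bond with SmI2 (divalent samarium) in THF/MeOH at −78 °C comes back to the route at 23. Here the face is chosen by the substrate alone, so the two C7 epimers would be separated at the stage of 23.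

Step 18. The Mitsunobu substitution at the hindered carbinol flanked by C8a may stall or proceed with allylic transposition (attack at the methylidene carbon), which would place the diazene on the wrong carbon and return an exocyclic alkene. The fallback sets out from 33 and avoids substitution altogether. Condensation with TsNHNH2 (EtOH, 23 °C) gives the C1 4-methylbenzenesulfonylhydrazone of 33 F2. Catecholborane (CHCl3, 0 °C) reduces its C=N bond, and NaOAc·3H2O at reflux expels sulfinate to the same allylic diazene 36, which loses N2 with alkene migration (Kabalka-type reduction of an enone tosylhydrazone) and comes back to the route at 37.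

Step 19. Oxygen delivery from the remote C7 hydroxyl may be too weak, so the peroxide may attack the α face or give a mixture of faces. The fallback sets out from 37 and inverts the facial outcome of an undirected electrophile. NBS in aqueous THF should form the bromonium ion on the face preferred without direction, and water opens it at the tertiary C2 from the opposite face (Markovnikov). This gives (3aβH,8aαH)-1α-bromo-2β,7β-dihydroxy-2α,7α-dimethyl-4β-(propan-2-yl)decahydroazulen-5α-yl 4-(benzyloxy)benzoate F3. K2CO3 in acetone then closes the epoxide with inversion at C1 and comes back to the route at 38.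

**Further compounds**

F1 | step 11 | (8aS)-6β,7β-epoxy-1,1-(ethylenedioxy)-7α-methyl-4-(propan-2-yl)-2,3,6,7,8,8a-hexahydroazulen-5(1H)-one | CC(C)C1=C2CCC3(OCCO3)[C@H]2C[C@@]4(C)O[C@H]4C1=O
F2 | step 18 | C1 4-methylbenzenesulfonylhydrazone of 33 | CC(C)[C@H]1[C@@H]2CC(=C)C(=NNS(=O)(=O)c3ccc(C)cc3)[C@H]2C[C@@](C)(O)C[C@@H]1OC(=O)c1ccc(OCc2ccccc2)cc1
F3 | step 19 | (3aβH,8aαH)-1α-bromo-2β,7β-dihydroxy-2α,7α-dimethyl-4β-(propan-2-yl)decahydroazulen-5α-yl 4-(benzyloxy)benzoate | CC(C)[C@H]1[C@@H]2C[C@@](C)(O)[C@H](Br)[C@H]2C[C@@](C)(O)C[C@@H]1OC(=O)c1ccc(OCc2ccccc2)cc1
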